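When you repeat this run, compare target with electrophile late on: in the midnight run target stands flat from 20.0 min to 40.0 min, at 25.7% and then 25.4%, while electrophile falls from 29.1% to 11.3%.

the same everywhere: electrophile 0.020 M

| flask | nucleophile | free base | remark | time |
|---|---|---|---|---|
| dawn | 0.022 M | 0.024 M | the very flask that is asked about, followed so far |  |
| midnight | 0.022 M | 0.016 M | run made earlier |  |
| flask | 0.0220 M | 0.0240 M |  | 1.5 h |

| run | time / min | target / % | electrophile / % |
|---|---|---|---|
| dawn | 1.00 | 6.8 | 92.8 |
| dawn | 3.00 | 16.5 | 81.3 |
| dawn | 6.00 | 21.3 | 64.2 |
| dawn | 8.00 | 24.4 | 57.1 |
| dawn | 12.0 | 27.7 | 43.4 |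
| dawn | 15.0 | 26.6 | 38.7 |
| midnight | 3.00 | 13.5 | 79.8 |
| midnight | 5.00 | 22.1 | 69.7 |
| midnight | 8.00 | 24.7 | 58.7 |
| midnight | 12.0 | 26.5 | 47.6 |
| midnight | 20.0 | 25.7 | 29.1 |
| midnight | 40.0 | 25.4 | 11.3 |

(scatter of a reading: 1 percentage point)

- the best time, 1.5 h at the latest, for target
- the amount of target, in percent of the electrophile charged, at that time

- in percentages every species weighs as the electrophile in it: one side product B counts as two
- what may be going on: electrophile + nucleophile -> acid set free + target; nucleophile + acid set free <-> protonated nucleophile; acid set free + free base <-> salt of the base; electrophile + acid set free -> side product A; electrophile + target -> side product B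

Electrophile makes target with nucleophile and burns target into side product B, and each making step sets free one acid, which free base or nucleophile takes up. Flat target means making and burning run equally, so electrophile decays pseudo-first-order, with 2 times the burning constant times target as its rate constant. That reading gives a burning constant of 4.63 M⁻¹ min⁻¹, and the first dawn reading gives a making constant of 3.40 M⁻¹ min⁻¹. Burning over making is the selectivity factor s, here 1.36. Electrophile stands in both rates and cancels, so watch free nucleophile: target rises while free nucleophile exceeds s times target.

Now take two extreme versions. If free base takes every acid, one nucleophile goes per making step, and the balance integrates to a peak of the nucleophile charge times s^(−s/(s−1)), which is 6.88 mM, or 34.4% of the electrophile. If nucleophile takes every acid, two go per step and the peak drops to 4.84 mM, or 24.2%. This flask has both takers, so I expect its peak between these, in the lower part, where dawn's highest reading of 27.7% stands.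

The forecast gives 26.8% at 0.23 h, with the words “The maximum is broad”.

The flask gives 27.2% at 0.291 h: the amount lies within its margin, and the time is later by a factor of 1.27.

    electrophile + nucleophile → acid set free + target (k = 3.50 M⁻¹ min⁻¹)
    nucleophile + acid set free ⇌ protonated nucleophile, settled at all times (K = 2.60 × 10⁵ M⁻¹)
    acid set free + free base ⇌ salt of the base, settled at all times (K = 91000 M⁻¹)
    electrophile + acid set free → side product A (k = 0.540 M⁻¹ min⁻¹)
    electrophile + target → side product B (k = 4.90 M⁻¹ min⁻¹)

At 0.291 h this flask holds 1.40 free nucleophile per target, beside the s of 1.36. The burning of target into side product B is the largest single effect on the peak of this flask: without that step the peak stands at 78.2% instead of 27.2%. In the neighbour with 0.050 M electrophile, the same band of 4.84 mM to 6.88 mM is 9.68% to 13.8% of its charge, and its best stands at 10.9%.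

The earlier runs and the new flask are simulated for substances that don't exist.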